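**Retrosynthetic overview**

1. The target is (2S)-naringenin with a (1E,3S)-3,7-dimethylocta-1,6-dienyl chain on C6; the last operation removes three MOM acetals from 17.
2. Key disconnection: ring C (O1, C2, C3, C4, C4a, C8a) is opened at C4–C4a and O1–C2, leading back to the ortho-iodoaryl (E)-cinnamate 14. Forward, one flask combines iodine–lithium exchange, O1-to-C4a acyl shift (anionic Fries) and a catalyst-controlled 6-endo oxa-Michael closure.
3. Enabling feature: in ring A the chain-bearing C6 lies between O5 and O7 and para to C8a–O1. Ring A without C4 is therefore a 4-alkenyl-3,5-dioxygenated phenol whose two ortho carbons (future C4a and C8) are equivalent, and O1 is its only free oxygen, so the 6-substitution pattern needs no regiocontrol.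
4. The phenol comes from phloroglucinol (mono-TIPS, bis-MOM), directed ortho-lithiation between the two OMOM groups, addition to (S)-citronellal (all ten chain carbons and C3'') and dehydration to the E-styrene. Ring B with C2 and C3 comes from 4-(methoxymethoxy)benzaldehyde and malonic acid.
5. Ring order: rings A and B are bought as arenes; ring C is the only ring constructed and is closed last.

Key step: step 9

Assumption: C3'' of the chain is carried unchanged from (S)-citronellal (same CIP ranking, no bond to the centre is touched), and of the two pseudoenantiomeric cinchona squaramides the one that delivers 2S is used.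

**Route**

Step 1
Reactants: 1 benzene-1,3,5-triol (phloroglucinol)
Product: 2 5-{[tri(propan-2-yl)silyl]oxy}benzene-1,3-diol
Conditions: TIPSCl (1 equiv), imidazole, DMF, 0 °C to rt; 1 in threefold excess
Reagents that add atoms: triisopropylsilyl chloride (TIPSCl), CC(C)[Si](Cl)(C(C)C)C(C)C
Why: Statistical O-silylation of a symmetric triol, in which the excess of water-soluble phloroglucinol should suppress bis-silylation and is washed out afterwards.

Step 2
Reactants: 2 5-{[tri(propan-2-yl)silyl]oxy}benzene-1,3-diol
Product: 3 {3,5-bis(methoxymethoxy)phenoxy}tri(propan-2-yl)silane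
Conditions: MOMCl, i-Pr2NEt, CH2Cl2, 0 °C to rt
Reagents that add atoms: chloromethyl methyl ether (MOMCl), COCCl
Why: Standard acetal formation (O-alkylation) on both free phenols under amine base, which leaves the hindered silyl ether untouched.

Step 3
Reactants: 3 {3,5-bis(methoxymethoxy)phenoxy}tri(propan-2-yl)silane; 4 (3S)-3,7-dimethyloct-6-enal ((S)-citronellal)
Product: 6 (1RS,3S)-1-{2,6-bis(methoxymethoxy)-4-[tri(propan-2-yl)silyloxy]phenyl}-3,7-dimethyloct-6-en-1-ol, via aryllithium 5 (not isolated)
Conditions: n-BuLi, THF, 0 °C; then 4, −78 to −20 °C; H2O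
Reagents that add atoms: none
Why: Directed ortho-metalation should occur only between the two chelating OMOM groups (the sites next to the bulky, non-coordinating OTIPS are shielded) and the aryllithium adds 1,2 to the aldehyde; the carbinol centre forms without control and is erased in step 4, while C3 (β to the carbonyl, not epimerisable) is carried through unchanged.

Step 4
Reactants: 6 (1RS,3S)-1-{2,6-bis(methoxymethoxy)-4-[tri(propan-2-yl)silyloxy]phenyl}-3,7-dimethyloct-6-en-1-ol
Product: 7 {4-[(1E,3S)-3,7-dimethylocta-1,6-dien-1-yl]-3,5-bis(methoxymethoxy)phenoxy}tri(propan-2-yl)silane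
Conditions: Burgess reagent, toluene, 50 °C (crude 6)
Reagents that add atoms: none
Why: Burgess dehydration (syn-elimination through the sulfamate ester) can only remove a C2'' hydrogen and so should give the conjugated styrene, with E geometry enforced by the 2,6-disubstituted aryl group and a non-acidic medium that disfavours cation–olefin cyclisation onto the remote alkene.

Step 5
Reactants: 7 {4-[(1E,3S)-3,7-dimethylocta-1,6-dien-1-yl]-3,5-bis(methoxymethoxy)phenoxy}tri(propan-2-yl)silane
Product: 8 4-[(1E,3S)-3,7-dimethylocta-1,6-dien-1-yl]-3,5-bis(methoxymethoxy)phenol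
Conditions: TBAF, THF, 0 °C; AcOH
Reagents that add atoms: none
Why: Fluoride-mediated cleavage of an aryl silyl ether (desilylation) is fast and should leave acetals and alkenes untouched.

Step 6
Reactants: 8 4-[(1E,3S)-3,7-dimethylocta-1,6-dien-1-yl]-3,5-bis(methoxymethoxy)phenol
Product: 9 4-[(1E,3S)-3,7-dimethylocta-1,6-dien-1-yl]-2-iodo-3,5-bis(methoxymethoxy)phenol
Conditions: I2 (1.0 equiv), NaHCO3, THF/H2O, 0 °C
Reagents that add atoms: iodine, [I][I]
Why: Electrophilic aromatic iodination of the phenoxide at a carbon that is ortho to O− and ortho/para to two OMOM groups should outrun any reaction at the twisted styrene or the trisubstituted alkene, and the two ortho carbons are equivalent so one equivalent of iodine can give only one mono-iodide.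

Step 7
Reactants: 10 4-(methoxymethoxy)benzaldehyde; 11 propanedioic acid (malonic acid)
Product: 13 (2E)-3-[4-(methoxymethoxy)phenyl]prop-2-enoic acid, via arylidenemalonic acid 12 (not isolated)
Conditions: pyridine, piperidine (cat.), 90 °C; cold aq. citric acid
Reagents that add atoms: none
Why: Knoevenagel–Doebner condensation with decarboxylation in the flask should give the E acid under basic conditions that spare the MOM acetal.

Step 8
Reactants: 9 4-[(1E,3S)-3,7-dimethylocta-1,6-dien-1-yl]-2-iodo-3,5-bis(methoxymethoxy)phenol; 13 (2E)-3-[4-(methoxymethoxy)phenyl]prop-2-enoic acid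
Product: 14 4-[(1E,3S)-3,7-dimethylocta-1,6-dien-1-yl]-2-iodo-3,5-bis(methoxymethoxy)phenyl (2E)-3-[4-(methoxymethoxy)phenyl]prop-2-enoate
Conditions: DCC, DMAP (cat.), CH2Cl2, 0 °C to rt
Reagents that add atoms: none
Why: Steglich esterification (carbodiimide activation, DMAP acyl transfer) acylates the phenol under neutral conditions and avoids an acid chloride and HCl that would endanger the acetals.

Step 9
Reactants: 14 4-[(1E,3S)-3,7-dimethylocta-1,6-dien-1-yl]-2-iodo-3,5-bis(methoxymethoxy)phenyl (2E)-3-[4-(methoxymethoxy)phenyl]prop-2-enoate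
Product: 17 (2S)-6-[(1E,3S)-3,7-dimethylocta-1,6-dien-1-yl]-5,7-bis(methoxymethoxy)-2-[4-(methoxymethoxy)phenyl]-2,3-dihydro-4H-chromen-4-one, via aryllithium 15 (not isolated), via 2'-hydroxychalcone 16 (not isolated)
Conditions: n-BuLi, toluene/THF (10:1), −95 °C; AcOH, −78 °C, cold filtration (Celite); then quinidine- or quinine-derived 3,5-bis(trifluoromethyl)phenyl squaramide (10 mol %, using the one that gives 2S), toluene, −20 to 0 °C
Reagents that add atoms: none
Why: Proposed new method: iodine–lithium exchange, expected to be faster than any addition of n-BuLi to the enoate, gives aryllithium 15, whose carbanion attacks the neighbouring ester carbonyl and, through a four-membered tetrahedral intermediate, moves the cinnamoyl group from O1 to C4a (anionic Fries rearrangement) to give chalcone 16 as its lithium phenoxide, freed by acetic acid. The bifunctional catalyst then activates O1–H with its tertiary amine and holds the C4 carbonyl with the squaramide N–H bonds, so that O1 adds to C2 in a 6-endo-trig oxa-Michael closure of ring C. The closest known reaction types are the halogen–metal-exchange-induced anionic Fries rearrangement of ortho-iodoaryl esters, the insertion of arynes into cinnamic acids that gives flavanones through the same ortho-acyl phenoxide, and the amine/hydrogen-bond-donor-catalysed cyclisation of 2'-hydroxychalcones; their merger in one flask on an enoate ester is what is new. The only new stereocentre, C2, is set by the catalyst, which exposes one diastereotopic face of the s-cis enone to O1. Regiochemistry needs no control because the two ortho carbons of the phenol were equivalent before iodination and only O1 is unprotected, so C4 and the ring oxygen must end up on the side para to the chain. Selectivity for 1,2-acyl transfer over conjugate addition rests on the proximity of the carbonyl carbon to the lithiated carbon, and the configuration at C2 should be protected because the peri C5–OMOM group twists the chalcone out of conjugation and makes ring closure effectively irreversible under the weakly basic catalyst.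

Step 10
Reactants: 17 (2S)-6-[(1E,3S)-3,7-dimethylocta-1,6-dien-1-yl]-5,7-bis(methoxymethoxy)-2-[4-(methoxymethoxy)phenyl]-2,3-dihydro-4H-chromen-4-one
Product: 19 (2S)-6-[(1E,3S)-3,7-dimethylocta-1,6-dien-1-yl]-5,7-dihydroxy-2-(4-hydroxyphenyl)-2,3-dihydro-4H-chromen-4-one, via tris(trimethylsilyl) ether 18 (not isolated)
Conditions: TMSOTf, 2,2'-bipyridyl, CH3CN, 0 °C to rt; then H2O
Reagents that add atoms: none
Why: Silyl triflate/2,2'-bipyridyl cleavage of aromatic MOM ethers (transfer of the methoxymethyl group to the pyridine nitrogen, aryl silyl ether formation, hydrolysis) runs without free Brønsted acid and should spare the electron-rich styrene, the trisubstituted alkene and the benzylic C2–O1 bond.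

**Compound list**

1 | benzene-1,3,5-triol (phloroglucinol) | Oc1cc(O)cc(O)c1 | starting material
2 | 5-{[tri(propan-2-yl)silyl]oxy}benzene-1,3-diol | Oc1cc(O)cc(O[Si](C(C)C)(C(C)C)C(C)C)c1 | intermediate
3 | {3,5-bis(methoxymethoxy)phenoxy}tri(propan-2-yl)silane | COCOc1cc(OCOC)cc(O[Si](C(C)C)(C(C)C)C(C)C)c1 | intermediate
4 | (3S)-3,7-dimethyloct-6-enal, (S)-citronellal | CC(C)=CCC[C@H](C)CC=O | starting material
5 | {2,6-bis(methoxymethoxy)-4-[tri(propan-2-yl)silyloxy]phenyl}lithium | [Li]c1c(OCOC)cc(O[Si](C(C)C)(C(C)C)C(C)C)cc1OCOC | intermediate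
6 | (1RS,3S)-1-{2,6-bis(methoxymethoxy)-4-[tri(propan-2-yl)silyloxy]phenyl}-3,7-dimethyloct-6-en-1-ol (both C1 epimers) | CC(C)=CCC[C@H](C)CC(O)c1c(OCOC)cc(O[Si](C(C)C)(C(C)C)C(C)C)cc1OCOC | intermediate
7 | {4-[(1E,3S)-3,7-dimethylocta-1,6-dien-1-yl]-3,5-bis(methoxymethoxy)phenoxy}tri(propan-2-yl)silane | CC(C)=CCC[C@H](C)/C=C/c1c(OCOC)cc(O[Si](C(C)C)(C(C)C)C(C)C)cc1OCOC | intermediate
8 | 4-[(1E,3S)-3,7-dimethylocta-1,6-dien-1-yl]-3,5-bis(methoxymethoxy)phenol | CC(C)=CCC[C@H](C)/C=C/c1c(OCOC)cc(O)cc1OCOC | intermediate
9 | 4-[(1E,3S)-3,7-dimethylocta-1,6-dien-1-yl]-2-iodo-3,5-bis(methoxymethoxy)phenol | CC(C)=CCC[C@H](C)/C=C/c1c(OCOC)cc(O)c(I)c1OCOC | intermediate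
10 | 4-(methoxymethoxy)benzaldehyde | COCOc1ccc(C=O)cc1 | starting material
11 | propanedioic acid (malonic acid) | OC(=O)CC(=O)O | starting material
12 | 2-{[4-(methoxymethoxy)phenyl]methylidene}propanedioic acid | COCOc1ccc(C=C(C(=O)O)C(=O)O)cc1 | intermediate
13 | (2E)-3-[4-(methoxymethoxy)phenyl]prop-2-enoic acid | COCOc1ccc(/C=C/C(=O)O)cc1 | intermediate
14 | 4-[(1E,3S)-3,7-dimethylocta-1,6-dien-1-yl]-2-iodo-3,5-bis(methoxymethoxy)phenyl (2E)-3-[4-(methoxymethoxy)phenyl]prop-2-enoate | CC(C)=CCC[C@H](C)/C=C/c1c(OCOC)cc(OC(=O)/C=C/c2ccc(OCOC)cc2)c(I)c1OCOC | intermediate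
15 | aryllithium from 14 (lithium in place of iodine) | CC(C)=CCC[C@H](C)/C=C/c1c(OCOC)cc(OC(=O)/C=C/c2ccc(OCOC)cc2)c([Li])c1OCOC | intermediate
16 | (2E)-1-{3-[(1E,3S)-3,7-dimethylocta-1,6-dien-1-yl]-6-hydroxy-2,4-bis(methoxymethoxy)phenyl}-3-[4-(methoxymethoxy)phenyl]prop-2-en-1-one | CC(C)=CCC[C@H](C)/C=C/c1c(OCOC)cc(O)c(C(=O)/C=C/c2ccc(OCOC)cc2)c1OCOC | intermediate
17 | (2S)-6-[(1E,3S)-3,7-dimethylocta-1,6-dien-1-yl]-5,7-bis(methoxymethoxy)-2-[4-(methoxymethoxy)phenyl]-2,3-dihydro-4H-chromen-4-one | CC(C)=CCC[C@H](C)/C=C/c1c(OCOC)cc2c(c1OCOC)C(=O)C[C@@H](c1ccc(OCOC)cc1)O2 | intermediate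
18 | (2S)-6-[(1E,3S)-3,7-dimethylocta-1,6-dien-1-yl]-5,7-bis(trimethylsilyloxy)-2-[4-(trimethylsilyloxy)phenyl]-2,3-dihydro-4H-chromen-4-one | CC(C)=CCC[C@H](C)/C=C/c1c(O[Si](C)(C)C)cc2c(c1O[Si](C)(C)C)C(=O)C[C@@H](c1ccc(O[Si](C)(C)C)cc1)O2 | intermediate
19 | (2S)-6-[(1E,3S)-3,7-dimethylocta-1,6-dien-1-yl]-5,7-dihydroxy-2-(4-hydroxyphenyl)-2,3-dihydro-4H-chromen-4-one | CC(C)=CCC[C@H](C)/C=C/c1c(O)cc2c(c1O)C(=O)C[C@@H](c1ccc(O)cc1)O2 | target

**Step count and risks**

Total steps: 10. Longest linear sequence: 9 steps (steps 1 to 6, 8, 9 and 10, from phloroglucinol).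

Steps most likely to fail:

1. Step 9. What may go wrong is insufficient facial discrimination in the oxa-Michael closure, or uncatalysed closure of the lithium phenoxide before the quench, so that configurational purity at C2 is lost. The fallback uses known chemistry and sets out from 14. Only the exchange/acyl-shift half of step 9 is run, and chalcone 16 is isolated after the acetic acid quench. Heating 16 with NaOAc in ethanol closes ring C without control and should give the C2-epimeric flavanone mixture F1. Kinetic resolution by asymmetric transfer hydrogenation with RuCl(p-cymene)[(R,R)-TsDPEN] and HCO2H/Et3N is expected to reduce the 2R epimer (matched for the cis alcohol) to the (2R,4R)-flavan-4-ol F2. The unreduced 2S ketone is separated by chromatography, and the route is rejoined at 17.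

2. Step 10. What may go wrong is silyl-triflate activation of the C4 carbonyl with reversible opening of ring C (epimerisation at C2, scrambling between the 6- and 8-substituted series once O5 is free), or incomplete cleavage of the least reactive acetal. The fallback moves the acetal cleavage in front of the stereocentre-forming step and sets out from 14. TESOTf/2,2'-bipyridyl in CH3CN should convert the three aryl MOM ethers directly into the tris(triethylsilyl) ether F3. Under the conditions of step 9 this gives its aryllithium F4, then the silylated chalcone F5, then the silylated flavanone F6. Buffered fluoride (TBAF/AcOH, THF, 0 °C) then removes the silyl groups under near-neutral conditions, and the route is rejoined at 19.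

3. Step 4. What may go wrong is ionisation of the very electron-rich benzylic sulfamate and capture of the cation by the C6''–C7'' alkene (Prins-type cyclohexane formation) instead of proton loss. The fallback avoids the benzylic alcohol, sets out from 3 and 4, and replaces steps 3 and 4. Lithiation of 3 as in step 3 (aryllithium 5) and quenching with iodine gives the aryl iodide F7. Condensation of 4 with TsNHNH2 in methanol gives the N-tosylhydrazone F8. Barluenga coupling of the two (Pd2(dba)3, XPhos, LiOtBu, dioxane, 90 °C; palladium carbene formation, aryl migration, β-hydride elimination from C2'') should give the E-styrene directly, and the route is rejoined at 7. Any loss of the silyl group under the alkoxide base only advances the material to 8.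

Further compounds
F1 | step 9 | (2RS)-6-[(1E,3S)-3,7-dimethylocta-1,6-dien-1-yl]-5,7-bis(methoxymethoxy)-2-[4-(methoxymethoxy)phenyl]-2,3-dihydro-4H-chromen-4-one (17 and its C2 epimer) | CC(C)=CCC[C@H](C)/C=C/c1c(OCOC)cc2c(c1OCOC)C(=O)CC(c1ccc(OCOC)cc1)O2
F2 | step 9 | (2R,4R)-6-[(1E,3S)-3,7-dimethylocta-1,6-dien-1-yl]-5,7-bis(methoxymethoxy)-2-[4-(methoxymethoxy)phenyl]-3,4-dihydro-2H-chromen-4-ol | CC(C)=CCC[C@H](C)/C=C/c1c(OCOC)cc2c(c1OCOC)[C@H](O)C[C@H](c1ccc(OCOC)cc1)O2
F3 | step 10 | 4-[(1E,3S)-3,7-dimethylocta-1,6-dien-1-yl]-2-iodo-3,5-bis(triethylsilyloxy)phenyl (2E)-3-[4-(triethylsilyloxy)phenyl]prop-2-enoate | CC(C)=CCC[C@H](C)/C=C/c1c(O[Si](CC)(CC)CC)cc(OC(=O)/C=C/c2ccc(O[Si](CC)(CC)CC)cc2)c(I)c1O[Si](CC)(CC)CC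
F4 | step 10 | aryllithium from F3 (lithium in place of iodine) | CC(C)=CCC[C@H](C)/C=C/c1c(O[Si](CC)(CC)CC)cc(OC(=O)/C=C/c2ccc(O[Si](CC)(CC)CC)cc2)c([Li])c1O[Si](CC)(CC)CC
F5 | step 10 | (2E)-1-{3-[(1E,3S)-3,7-dimethylocta-1,6-dien-1-yl]-6-hydroxy-2,4-bis(triethylsilyloxy)phenyl}-3-[4-(triethylsilyloxy)phenyl]prop-2-en-1-one | CC(C)=CCC[C@H](C)/C=C/c1c(O[Si](CC)(CC)CC)cc(O)c(C(=O)/C=C/c2ccc(O[Si](CC)(CC)CC)cc2)c1O[Si](CC)(CC)CC
F6 | step 10 | (2S)-6-[(1E,3S)-3,7-dimethylocta-1,6-dien-1-yl]-5,7-bis(triethylsilyloxy)-2-[4-(triethylsilyloxy)phenyl]-2,3-dihydro-4H-chromen-4-one | CC(C)=CCC[C@H](C)/C=C/c1c(O[Si](CC)(CC)CC)cc2c(c1O[Si](CC)(CC)CC)C(=O)C[C@@H](c1ccc(O[Si](CC)(CC)CC)cc1)O2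
F7 | step 4 | {4-iodo-3,5-bis(methoxymethoxy)phenoxy}tri(propan-2-yl)silane | COCOc1cc(O[Si](C(C)C)(C(C)C)C(C)C)cc(OCOC)c1I
F8 | step 4 | N'-[(1E,3S)-3,7-dimethyloct-6-en-1-ylidene]-4-methylbenzenesulfonohydrazide | CC(C)=CCC[C@H](C)C/C=N/NS(=O)(=O)c1ccc(C)cc1
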